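**Retrosynthetic overview**
1. Target 21 ⇐ reductive SN1′ opening of a C9–O–C15 oxa bridge in oxanorbornene 18; this gives C8=C9, C16H2 and the 15-OH together.
2. 18 ⇐ key step: type-2 intramolecular furan Diels–Alder reaction of acetoxy-enal 16 (new bonds C9–C10 and C14–C15). The cyclohexene and the 11-membered ring close in one operation on a preformed cyclopentene.
3. 16 ⇐ 4-substituted cyclopentenone 12 (hydroxymethylation, 1,2-reduction, oxidation, inverting acetate) ⇐ (R)-4-silyloxycyclopentenone 9 + alkenyl-metal from alkyne 8 (sets C11).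
4. 8 ⇐ (S)-citronellyl bromide 1 (C5 stereocentre) + 3-bromo-2-methylfuran 2, prenyl cleavage, acetylide homologation.
5. Ring order: cyclopentene (purchased) → six- and eleven-membered rings together → bridge removal.

Assumption: 1, 2 and 9 are bought (1 and 9 enantiopure); atom labels used below are C1(=CH2), C2–C4, C5(Me), C6, C7, C8=C9(Me), C10, C11, C12, C13(OAc), C14(CH2OH), C15(OH), C16, so the target is (5S,10S,11R,13R,14R,15S).

**Step 1**
Reactants: 1 (S)-citronellyl bromide [(6S)-8-bromo-2,6-dimethyloct-2-ene]; 2 3-bromo-2-methylfuran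
Product: 4 3-[(3S)-3,7-dimethyloct-6-en-1-yl]-2-methylfuran, via alkylzinc bromide 3 (not isolated)
Conditions: Zn dust, I2 (5 mol %), DMA, 70 °C; then 2, Pd(OAc)2 (2 mol %), SPhos (4 mol %), THF, 40 °C
Reagents that add atoms: none
Why: Negishi sp3–sp2 coupling of the primary alkylzinc bromide with the heteroaryl bromide leaves the trisubstituted alkene untouched, and the chiral-pool C5 centre is remote from every reacting atom.

**Step 2**
Reactants: 4 3-[(3S)-3,7-dimethyloct-6-en-1-yl]-2-methylfuran
Product: 6 (4R)-4-methyl-6-(2-methylfuran-3-yl)hexan-1-ol, via aldehyde 5 (not isolated)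
Conditions: OsO4 (2 mol %), NaIO4 (4 equiv), 2,6-lutidine, dioxane/H2O 3:1, rt; crude, NaBH4, MeOH, 0 °C
Reagents that add atoms: sodium periodate, [Na+].[O-]I(=O)(=O)=O (terminal source of the new O, relayed by catalytic osmium tetroxide, O=[Os](=O)(=O)=O)
Why: Lemieux–Johnson oxidative cleavage attacks the electron-rich trisubstituted alkene in preference to the aromatic furan (which ozone or peracids would destroy), and borohydride reduction of the crude aldehyde gives the primary alcohol without touching C5.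

**Step 3**
Reactants: 6 (4R)-4-methyl-6-(2-methylfuran-3-yl)hexan-1-ol
Product: 7 3-[(3R)-6-iodo-3-methylhexyl]-2-methylfuran
Conditions: PPh3, imidazole, I2, CH2Cl2, 0 °C → rt
Reagents that add atoms: iodine, II
Why: Appel-type iodination converts the primary alcohol into the iodide by SN2 under buffered, non-acidic conditions that the furan tolerates.

**Step 4**
Reactants: 7 3-[(3R)-6-iodo-3-methylhexyl]-2-methylfuran
Product: 8 2-methyl-3-[(3S)-3-methyloct-7-yn-1-yl]furan
Conditions: lithium acetylide–ethylenediamine complex (2 equiv), DMSO, 15 °C → rt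
Reagents that add atoms: lithium acetylide–ethylenediamine complex, [Li+].[C-]#C.NCCN
Why: SN2 alkylation of acetylide by the unhindered primary iodide installs C1 and the future exocyclic methylene carbon as a terminal alkyne.

**Step 5**
Reactants: 8 2-methyl-3-[(3S)-3-methyloct-7-yn-1-yl]furan; 9 (4R)-4-[(tert-butyldimethylsilyl)oxy]cyclopent-2-en-1-one
Product: 12 (4R)-4-[(6S)-6-methyl-8-(2-methylfuran-3-yl)oct-1-en-2-yl]cyclopent-2-en-1-one, via alkenylalane 10 (not isolated), via silyloxy ketone 11 (not isolated)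
Conditions: DIBAL-H (1.05 equiv), Ni(dppp)Cl2 (3 mol %), THF, 0 °C → rt; then 9 (0.8 equiv), IMesCuCl (5 mol %), −78 → −30 °C; aq. NH4Cl; crude, DBU, CH2Cl2, −20 °C
Reagents that add atoms: none
Why: Nickel-catalysed Markovnikov hydroalumination gives the 1,1-disubstituted alkenylalane, its copper-catalysed conjugate addition occurs anti to the neighbouring silyloxy group (fixing C11 as R), and E1cB loss of silanol from the β-silyloxy ketone relocates the enone to C14=C10 (conjugate addition–elimination).

**Step 6**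
Reactants: 12 (4R)-4-[(6S)-6-methyl-8-(2-methylfuran-3-yl)oct-1-en-2-yl]cyclopent-2-en-1-one
Product: 13 (4R)-2-(hydroxymethyl)-4-[(6S)-6-methyl-8-(2-methylfuran-3-yl)oct-1-en-2-yl]cyclopent-2-en-1-one
Conditions: aq. HCHO (37 %, 3 equiv), imidazole (0.5 equiv), THF/H2O 1:1, rt
Reagents that add atoms: formaldehyde, C=O
Why: Morita–Baylis–Hillman reaction in which imidazole adds reversibly to the enone β-carbon and the resulting enolate captures formaldehyde at C14, creating no new stereocentre and leaving C11 untouched.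

**Step 7**
Reactants: 13 (4R)-2-(hydroxymethyl)-4-[(6S)-6-methyl-8-(2-methylfuran-3-yl)oct-1-en-2-yl]cyclopent-2-en-1-one
Product: 14 (1S,4R)-2-(hydroxymethyl)-4-[(6S)-6-methyl-8-(2-methylfuran-3-yl)oct-1-en-2-yl]cyclopent-2-en-1-ol
Conditions: NaBH4, CeCl3·7H2O, MeOH, −78 °C
Reagents that add atoms: none
Why: Luche 1,2-reduction delivers hydride to the cerium-activated carbonyl from the face opposite the bulky C11 alkenyl group, giving the cis-1,4 (13S) allylic alcohol without conjugate reduction.

**Step 8**
Reactants: 14 (1S,4R)-2-(hydroxymethyl)-4-[(6S)-6-methyl-8-(2-methylfuran-3-yl)oct-1-en-2-yl]cyclopent-2-en-1-ol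
Product: 15 (3R,5S)-5-hydroxy-3-[(6S)-6-methyl-8-(2-methylfuran-3-yl)oct-1-en-2-yl]cyclopent-1-ene-1-carbaldehyde
Conditions: TEMPO (10 mol %), PhI(OAc)2 (1.1 equiv), CH2Cl2, rt
Reagents that add atoms: none
Why: TEMPO/PhI(OAc)2 oxidation is chemoselective for the primary allylic alcohol over the hindered secondary one, stops at the enal and tolerates the furan and alkenes.

**Step 9**
Reactants: 15 (3R,5S)-5-hydroxy-3-[(6S)-6-methyl-8-(2-methylfuran-3-yl)oct-1-en-2-yl]cyclopent-1-ene-1-carbaldehyde
Product: 16 (1R,4R)-2-formyl-4-[(6S)-6-methyl-8-(2-methylfuran-3-yl)oct-1-en-2-yl]cyclopent-2-en-1-yl acetate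
Conditions: AcOH, PPh3, DIAD, toluene, −20 → 0 °C
Reagents that add atoms: acetic acid, CC(=O)O
Why: Mitsunobu esterification, in which SN2 displacement of the alkoxyphosphonium by acetate inverts C13 to R and so places the acetate trans to the C11 side chain as in the target.

**Step 10**
Reactants: 16 (1R,4R)-2-formyl-4-[(6S)-6-methyl-8-(2-methylfuran-3-yl)oct-1-en-2-yl]cyclopent-2-en-1-yl acetate
Product: 18 oxa-bridged cycloadduct alcohol (7-oxanorbornene carrying the new six- and eleven-membered rings; full description in the compound list), via cycloadduct aldehyde 17 (not isolated)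
Conditions: MeAlCl2 (2.2 equiv), CH2Cl2 (1 mM), −78 °C, 12 h; then EtOH (excess), NaBH4, −78 → −30 °C
Reagents that add atoms: none
Why: Proposed new method: a macrocyclising type-2 intramolecular furan Diels–Alder reaction in which the Lewis-acid-activated enal C10=C14 adds across furan C9/C15 (the hindered methyl-bearing C9 meets the CH carbon C10 and the free C15 meets the quaternary-forming C14), the C1–C7 tether being held on the endo side and on the cyclopentene face syn to itself and anti to the acetate, so that the six- and eleven-membered rings form together with C10, C14 and C15 set as required (O bridge cis to H-10 and to CHO), low temperature shifting the furan equilibrium to the adduct and immediate borohydride reduction of the aldehyde blocking cycloreversion; the closest known reactions are type-2 intramolecular Diels–Alder reactions giving bridgehead alkenes and alkylaluminium chloride-promoted intramolecular furan Diels–Alder reactions at −78 °C.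

**Step 11**
Reactants: 18 oxa-bridged cycloadduct alcohol
Product: 21 CNP0228496.1 (target), via primary TES ether 19 (not isolated), via bis-TES ether 20 (not isolated)
Conditions: TESOTf (1.1 equiv), 2,6-lutidine (1.1 equiv), CH2Cl2, −78 °C; Et3SiH (10 equiv), TESOTf (0.3 equiv), −78 → −40 °C; aq. NaHCO3; crude, HF·pyridine, pyridine, THF, 0 °C → rt
Reagents that add atoms: none
Why: Proposed new method: after in situ silylation of the primary alcohol, silyl triflate ionises the strained tertiary allylic bridgehead C9–O bond to an allyl cation (C9–C8–C16) that takes hydride from triethylsilane at the less hindered terminus C16 (SN1′ ionic hydrogenation), giving the tetrasubstituted C8=C9 alkene while the C15–O bond and its configuration are kept, and buffered HF then removes both silyl groups without acetate migration; the closest known reactions are silyl triflate/Et3SiH reductive cleavage of acetals and allylic ethers and the reductive ring-opening of oxabicyclic alkenes.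

**Compound list**
1 | (S)-citronellyl bromide, (6S)-8-bromo-2,6-dimethyloct-2-ene | CC(C)=CCC[C@H](C)CCBr | starting material
2 | 3-bromo-2-methylfuran | Cc1occc1Br | starting material
3 | [(3S)-3,7-dimethyloct-6-en-1-yl]zinc bromide | CC(C)=CCC[C@H](C)CC[Zn]Br | intermediate (not isolated)
4 | 3-[(3S)-3,7-dimethyloct-6-en-1-yl]-2-methylfuran | CC(C)=CCC[C@H](C)CCc1ccoc1C | intermediate
5 | (4R)-4-methyl-6-(2-methylfuran-3-yl)hexanal | O=CCC[C@H](C)CCc1ccoc1C | intermediate (not isolated)
6 | (4R)-4-methyl-6-(2-methylfuran-3-yl)hexan-1-ol | OCCC[C@H](C)CCc1ccoc1C | intermediate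
7 | 3-[(3R)-6-iodo-3-methylhexyl]-2-methylfuran | ICCC[C@H](C)CCc1ccoc1C | intermediate
8 | 2-methyl-3-[(3S)-3-methyloct-7-yn-1-yl]furan | C#CCCC[C@H](C)CCc1ccoc1C | intermediate
9 | (4R)-4-[(tert-butyldimethylsilyl)oxy]cyclopent-2-en-1-one | O=C1C=C[C@H](O[Si](C)(C)C(C)(C)C)C1 | starting material
10 | diisobutyl[(6S)-6-methyl-8-(2-methylfuran-3-yl)oct-1-en-2-yl]alumane | C=C([Al](CC(C)C)CC(C)C)CCC[C@H](C)CCc1ccoc1C | intermediate (not isolated)
11 | (3S,4R)-4-[(tert-butyldimethylsilyl)oxy]-3-[(6S)-6-methyl-8-(2-methylfuran-3-yl)oct-1-en-2-yl]cyclopentan-1-one (3,4-trans) | O=C1C[C@@H](O[Si](C)(C)C(C)(C)C)[C@H](C(=C)CCC[C@H](C)CCc2ccoc2C)C1 | intermediate (not isolated)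
12 | (4R)-4-[(6S)-6-methyl-8-(2-methylfuran-3-yl)oct-1-en-2-yl]cyclopent-2-en-1-one | O=C1C=C[C@H](C(=C)CCC[C@H](C)CCc2ccoc2C)C1 | intermediate
13 | (4R)-2-(hydroxymethyl)-4-[(6S)-6-methyl-8-(2-methylfuran-3-yl)oct-1-en-2-yl]cyclopent-2-en-1-one | O=C1C(CO)=C[C@H](C(=C)CCC[C@H](C)CCc2ccoc2C)C1 | intermediate
14 | (1S,4R)-2-(hydroxymethyl)-4-[(6S)-6-methyl-8-(2-methylfuran-3-yl)oct-1-en-2-yl]cyclopent-2-en-1-ol (1,4-cis) | O[C@@H]1C(CO)=C[C@H](C(=C)CCC[C@H](C)CCc2ccoc2C)C1 | intermediate
15 | (3R,5S)-5-hydroxy-3-[(6S)-6-methyl-8-(2-methylfuran-3-yl)oct-1-en-2-yl]cyclopent-1-ene-1-carbaldehyde | O[C@@H]1C(C=O)=C[C@H](C(=C)CCC[C@H](C)CCc2ccoc2C)C1 | intermediate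
16 | (1R,4R)-2-formyl-4-[(6S)-6-methyl-8-(2-methylfuran-3-yl)oct-1-en-2-yl]cyclopent-2-en-1-yl acetate (1,4-trans) | CC(=O)O[C@H]1C(C=O)=C[C@H](C(=C)CCC[C@H](C)CCc2ccoc2C)C1 | intermediate
17 | cycloadduct aldehyde: 7-oxanorbornene (O bridging C9(Me) and C15(H), alkene C8=C16) endo-fused through C10–C14 to the 13-acetoxycyclopentane, CHO on C14, C8 and C11 spanned by C1–C7 (11-membered ring, C1=CH2, 5S); O bridge, H-10 and CHO on the same exo face; C11 and C13 as in 16 | C=C1CCC[C@H](C)CCC2=C[C@@H]3O[C@@]2(C)[C@@H]4[C@H]1C[C@@H](OC(C)=O)[C@]34C=O | intermediate (not isolated)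
18 | cycloadduct alcohol: 17 with CH2OH in place of CHO on C14 | C=C1CCC[C@H](C)CCC2=C[C@@H]3O[C@@]2(C)[C@@H]4[C@H]1C[C@@H](OC(C)=O)[C@]34CO | intermediate
19 | primary triethylsilyl ether of 18 | C=C1CCC[C@H](C)CCC2=C[C@@H]3O[C@@]2(C)[C@@H]4[C@H]1C[C@@H](OC(C)=O)[C@]34CO[Si](CC)(CC)CC | intermediate (not isolated)
20 | bis(triethylsilyl) ether of 21 (on the C14 CH2O and on O15) | C=C1CCC[C@H](C)CCC2=C(C)[C@@H]3[C@H]1C[C@@H](OC(C)=O)[C@]3(CO[Si](CC)(CC)CC)[C@@H](O[Si](CC)(CC)CC)C2 | intermediate (not isolated)
21 | CNP0228496.1: (5S,10S,11R,13R,14R,15S)-13-acetoxy-14-(hydroxymethyl)-5,9-dimethyl-1-methylidene tricycle (cycloundec-8-ene C1–C11; cyclohexene C8=C9–C10–C14–C15–C16; cyclopentane C10–C11–C12–C13–C14) with 15-OH | C=C1CCC[C@H](C)CCC2=C(C)[C@@H]3[C@H]1C[C@@H](OC(C)=O)[C@]3(CO)[C@@H](O)C2 | target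

**Totals and risks**
Total steps: 11. Longest linear sequence: 11 (1 → 21; 2 and 9 enter as purchased building blocks).

The three steps most likely to fail:

Step 10, the ring-forming cycloaddition. It can fail through an unfavourable furan equilibrium, oligomerisation, Friedel–Crafts alkylation or loss of acetate, or by taking the exo mode (which would give the 15-epimer). The fallback sets out from 16. Trimethyl orthoformate with catalytic PPTS in MeOH gives the dimethyl acetal F1. Catalytic TMSOTf in CH2Cl2 (1 mM, −78 °C) ionises it to an alkoxyallyl cation, a much stronger 2π partner, and a cationic (ionic) Diels–Alder reaction gives the acetal-protected cycloadduct F2. Cold hydrolysis (PPTS, acetone/H2O, 0 °C) releases 17, which is reduced at once with NaBH4, and the route is rejoined at 18.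

Step 11, the reductive bridge opening. The allyl cation could be trapped by the exocyclic alkene, lose a proton, or take hydride at C9. The fallback sets out from 18. Chlorodiisopropylsilane and imidazole give the diisopropylsilyl ether F3, which carries a tethered Si–H. Catalytic TMSOTf at −78 °C ionises the bridge, the tethered hydride is delivered intramolecularly on the exo face faster than any competing capture, and the silylium is caught by O15 to give the cyclic diisopropylsilylene F4. HF·pyridine removes the silylene, and the route is rejoined at 21.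

Step 9, the Mitsunobu inversion. The alcohol sits next to an enal, so SN2′ attack at C10 or elimination could compete with SN2. The fallback sets out from 13 and replaces steps 7–9. Reagent-controlled Corey–Bakshi–Shibata reduction ((S)-Me-CBS, catecholborane, toluene, −78 °C) gives the trans-diol F5 directly. TEMPO/PhI(OAc)2 oxidises its primary alcohol to the trans-hydroxy enal F6, and Ac2O/pyridine/DMAP acetylates with retention; the route is rejoined at 16.

**Further compounds**
F1 | step 10 | (1R,4R)-2-(dimethoxymethyl)-4-[(6S)-6-methyl-8-(2-methylfuran-3-yl)oct-1-en-2-yl]cyclopent-2-en-1-yl acetate | CC(=O)O[C@H]1C(C(OC)OC)=C[C@H](C(=C)CCC[C@H](C)CCc2ccoc2C)C1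
F2 | step 10 | dimethyl acetal of cycloadduct aldehyde 17 | C=C1CCC[C@H](C)CCC2=C[C@@H]3O[C@@]2(C)[C@@H]4[C@H]1C[C@@H](OC(C)=O)[C@]34C(OC)OC
F3 | step 11 | diisopropylsilyl (Si–H) ether of 18 | C=C1CCC[C@H](C)CCC2=C[C@@H]3O[C@@]2(C)[C@@H]4[C@H]1C[C@@H](OC(C)=O)[C@]34CO[SiH](C(C)C)C(C)C
F4 | step 11 | cyclic diisopropylsilylene of 21 (bridging the C14 CH2O and O15) | C=C1CCC[C@H](C)CCC2=C(C)[C@@H]3[C@H]1C[C@@H](OC(C)=O)[C@@]34CO[Si](C(C)C)(C(C)C)O[C@H]4C2
F5 | step 9 | (1R,4R)-2-(hydroxymethyl)-4-[(6S)-6-methyl-8-(2-methylfuran-3-yl)oct-1-en-2-yl]cyclopent-2-en-1-ol | O[C@H]1C(CO)=C[C@H](C(=C)CCC[C@H](C)CCc2ccoc2C)C1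
F6 | step 9 | (3R,5R)-5-hydroxy-3-[(6S)-6-methyl-8-(2-methylfuran-3-yl)oct-1-en-2-yl]cyclopent-1-ene-1-carbaldehyde | O[C@H]1C(C=O)=C[C@H](C(=C)CCC[C@H](C)CCc2ccoc2C)C1
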